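**Strategy**

Phyltetralin is cut at the C1–C8a aryl bond after imagining an extra bond between C1 and C4. Both carbons of ring B are benzylic to a veratryl ring and sit 1,4 to each other, so that extra bond turns C1–C2–C3–C4 into the cyclobutane of a head-to-head dimer of 3,4-dimethoxycinnamic acid. In the forward sense, acid opens this strained diaryl-flanked bond and the 4-methoxybenzylic cation alkylates the neighbouring arene, creating ring B, the C1 stereocentre and the C4 methylene in one operation. The precursor is an enantiopure cyclobutane with cis aryl groups and trans methoxymethyl groups, reached from a template-directed [2+2] photodimer by anhydride desymmetrisation, epimerisation, reduction and methylation.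

Key step: step 9

Assumption: quinine is taken to open anhydride 6 in the sense it shows with other cis-fused succinic anhydrides (ester on the R-configured carbon, acid on the S-configured one). If 6 responds in the opposite sense, its pseudoenantiomer quinidine is used in step 5 and nothing else changes.

Numbering: tetralin numbering of the target is used; C1 carries the pendant aryl group and ring B is the saturated ring (C1–C4, C4a, C8a).

**Route**

Step 1
Reactants: 1 (E)-3,4-dimethoxycinnamic acid (2 equiv); 2 1,8-dihydroxynaphthalene
Product: 3 naphthalene-1,8-diyl bis[(E)-3-(3,4-dimethoxyphenyl)prop-2-enoate]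
Conditions: DCC (2.4 equiv), DMAP (0.2 equiv), CH2Cl2, 0 °C to rt
Reagents that add atoms: none
Why: Steglich esterification (carbodiimide activation, DMAP acyl transfer) should acylate both peri hydroxyl groups of the diol without touching the E alkenes; no stereocentre is formed.

Step 2
Reactants: 3 naphthalene-1,8-diyl bis[(E)-3-(3,4-dimethoxyphenyl)prop-2-enoate]
Product: 4 naphthalene-1,8-diyl (1R,2S,3R,4S)-3,4-bis(3,4-dimethoxyphenyl)cyclobutane-1,2-dicarboxylate (cyclic diester, meso)
Conditions: hν (365 nm), finely ground crystalline solid, rt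
Reagents that add atoms: none
Why: Template-directed [2+2] photocycloaddition: the peri diester holds the two cinnamoyl arms stacked head-to-head within bonding distance, so the two E alkenes add suprafacially to give only the syn head-to-head (β-truxinate) cyclobutane, whose four new centres are fixed as aryl cis to aryl, ester cis to ester and each aryl trans to its neighbouring ester.

Step 3
Reactants: 4 cyclic naphthalene-1,8-diyl diester
Product: 5 (1R,2S,3R,4S)-3,4-bis(3,4-dimethoxyphenyl)cyclobutane-1,2-dicarboxylic acid (meso)
Conditions: KOH, THF/H2O, 50 °C; then aq. HCl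
Reagents that add atoms: potassium hydroxide, [K+].[OH-] (its oxygen ends in each CO2H)
Why: Saponification of the two aryl esters by acyl–oxygen cleavage should release the meso diacid and the reusable template 2, the carboxylates formed being inert to epimerisation under these conditions.

Step 4
Reactants: 5 meso diacid
Product: 6 (1R,5S,6R,7S)-6,7-bis(3,4-dimethoxyphenyl)-3-oxabicyclo[3.2.0]heptane-2,4-dione (meso anhydride)
Conditions: Ac2O, 120 °C; then evaporation
Reagents that add atoms: none
Why: Dehydrative cyclisation through the mixed acetic anhydride: the cis-1,2-diacid closes to the five-membered cyclic anhydride, which on a cyclobutane can only be cis-fused, so the meso configuration is kept.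

Step 5
Reactants: 6 meso anhydride
Product: 7 (1S,2R,3S,4R)-3,4-bis(3,4-dimethoxyphenyl)-2-(methoxycarbonyl)cyclobutane-1-carboxylic acid (cis hemiester; relative configuration as in 5)
Conditions: quinine (1.1 equiv), MeOH (3 equiv), toluene, −55 °C; then aq. HCl
Reagents that add atoms: methanol, CO
Why: Cinchona-alkaloid-mediated desymmetrising methanolysis of a meso anhydride: the quinine–methanol complex should deliver methanol to one of the two enantiotopic carbonyl groups, which creates no new centre but turns the four existing ones into a single enantiomer with the ester on the carbon that is inverted next.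

Step 6
Reactants: 7 cis hemiester
Product: 8 (1S,2S,3S,4R)-3,4-bis(3,4-dimethoxyphenyl)-2-(methoxycarbonyl)cyclobutane-1-carboxylic acid (CO2Me trans to CO2H and cis to the C3 aryl)
Conditions: NaOMe (4 equiv), MeOH, 65 °C; then aq. HCl
Reagents that add atoms: none
Why: Base-mediated thermodynamic epimerisation: methoxide can enolise only the ester-bearing carbon (the neighbouring carboxylate resists a second deprotonation and methoxide exchange on the methyl ester is degenerate), and reprotonation should settle that carbon trans to the carboxylate, as in the classical change of β- into neo-truxinic acid derivatives, so exactly one defined centre is inverted.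

Step 7
Reactants: 8 trans hemiester
Product: 9 [(1S,2S,3R,4S)-3,4-bis(3,4-dimethoxyphenyl)cyclobutane-1,2-diyl]dimethanol
Conditions: LiAlH4, THF, 0 °C to 65 °C; then H2O, aq. NaOH
Reagents that add atoms: none
Why: Hydride reduction with LiAlH4 takes both the ester and the carboxylate to primary alcohols without touching the four C–H stereocentres.

Step 8
Reactants: 9 trans diol
Product: 10 (1S,2R,3S,4S)-1,2-bis(3,4-dimethoxyphenyl)-3,4-bis(methoxymethyl)cyclobutane (aryl groups cis, methoxymethyl groups trans, the C4 arm cis to the C1 aryl)
Conditions: NaH, MeI, THF/DMF, 0 °C to rt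
Reagents that add atoms: iodomethane, CI
Why: Williamson etherification of the two primary alkoxides with iodomethane; capping both hydroxyl groups also keeps them from trapping the cation of step 9 as a tetrahydrofuran.

Step 9
Reactants: 10 (1S,2R,3S,4S)-1,2-bis(3,4-dimethoxyphenyl)-3,4-bis(methoxymethyl)cyclobutane
Product: 12 phyltetralin, via ring-opened benzylic cation 11 (not isolated)
Conditions: TfOH (10 mol %), (CF3)2CHOH, 0 °C to rt, argon, dark
Reagents that add atoms: none
Why: Triflic acid in the cation-stabilising solvent should protonate the long, strained bond between the two aryl-bearing ring carbons, placing a CH2 at one of them and the 4-methoxybenzylic cation 11 at the other; because the opened chain is C2-symmetric it does not matter which carbon takes the proton. The cation then alkylates the veratryl ring of the new benzyl arm at its C6 position (para to the 3-methoxy group, the unhindered site ortho to the tether), forming C1–C8a, and loss of the arenium proton returns the acid. The closest known reaction type is the acid- or hole-promoted ring expansion of electron-rich 1,2-diarylcyclobutanes (dimers of anethole- and asarone-type styrenes) to 1-aryltetralins, and the closing half is the familiar Friedel–Crafts cyclisation of benzylic cations of dibenzylbutane lignans. Ring B closes in a six-membered Friedel–Crafts mode (6-endo with respect to the attacked arene bond) through a half-chair. The new C1 centre is substrate-controlled: the pendant aryl group takes the pseudo-equatorial position anti to the C2 methoxymethyl arm, which is itself trans to the C3 arm, giving the 1,2-trans-2,3-trans (1R,2S,3S) array, while C2 and C3 are never touched. The step needs cleavage of the diaryl-flanked bond in preference to the two lateral ring bonds and no proton loss from 11 towards C2; the first should follow from donor assistance at both ends of that bond, relief of the eclipsed cis-diaryl pair and inductive deactivation of the lateral bonds by the CH2OMe groups, the second from the speed of intramolecular attack by a dimethoxyarene in a cold, non-basic medium.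

**Compound list**

1 | (E)-3,4-dimethoxycinnamic acid | COc1ccc(/C=C/C(=O)O)cc1OC | starting material
2 | 1,8-dihydroxynaphthalene | Oc1cccc2cccc(O)c12 | starting material
3 | naphthalene-1,8-diyl bis[(E)-3-(3,4-dimethoxyphenyl)prop-2-enoate] | COc1ccc(/C=C/C(=O)Oc2cccc3cccc(OC(=O)/C=C/c4ccc(OC)c(OC)c4)c23)cc1OC | intermediate
4 | naphthalene-1,8-diyl (1R,2S,3R,4S)-3,4-bis(3,4-dimethoxyphenyl)cyclobutane-1,2-dicarboxylate, cyclic diester, meso | O=C1Oc2cccc3cccc(c23)OC(=O)[C@H]4[C@@H]1[C@H](c5ccc(OC)c(OC)c5)[C@@H]4c6ccc(OC)c(OC)c6 | intermediate
5 | (1R,2S,3R,4S)-3,4-bis(3,4-dimethoxyphenyl)cyclobutane-1,2-dicarboxylic acid, meso | OC(=O)[C@H]1[C@@H](C(=O)O)[C@H](c2ccc(OC)c(OC)c2)[C@@H]1c1ccc(OC)c(OC)c1 | intermediate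
6 | (1R,5S,6R,7S)-6,7-bis(3,4-dimethoxyphenyl)-3-oxabicyclo[3.2.0]heptane-2,4-dione, meso | O=C1OC(=O)[C@H]2[C@@H]1[C@H](c1ccc(OC)c(OC)c1)[C@@H]2c1ccc(OC)c(OC)c1 | intermediate
7 | (1S,2R,3S,4R)-3,4-bis(3,4-dimethoxyphenyl)-2-(methoxycarbonyl)cyclobutane-1-carboxylic acid | COC(=O)[C@H]1[C@@H](C(=O)O)[C@H](c2ccc(OC)c(OC)c2)[C@@H]1c1ccc(OC)c(OC)c1 | intermediate
8 | (1S,2S,3S,4R)-3,4-bis(3,4-dimethoxyphenyl)-2-(methoxycarbonyl)cyclobutane-1-carboxylic acid | COC(=O)[C@@H]1[C@@H](C(=O)O)[C@H](c2ccc(OC)c(OC)c2)[C@@H]1c1ccc(OC)c(OC)c1 | intermediate
9 | [(1S,2S,3R,4S)-3,4-bis(3,4-dimethoxyphenyl)cyclobutane-1,2-diyl]dimethanol | OC[C@@H]1[C@@H](CO)[C@H](c2ccc(OC)c(OC)c2)[C@@H]1c1ccc(OC)c(OC)c1 | intermediate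
10 | (1S,2R,3S,4S)-1,2-bis(3,4-dimethoxyphenyl)-3,4-bis(methoxymethyl)cyclobutane | COC[C@@H]1[C@@H](COC)[C@H](c2ccc(OC)c(OC)c2)[C@@H]1c1ccc(OC)c(OC)c1 | intermediate
11 | (2S,3S)-1,4-bis(3,4-dimethoxyphenyl)-2,3-bis(methoxymethyl)butan-1-ylium, ring-opened benzylic cation | COC[C@@H]([CH+]c1ccc(OC)c(OC)c1)[C@@H](COC)Cc1ccc(OC)c(OC)c1 | intermediate
12 | phyltetralin, (1R,2S,3S)-1-(3,4-dimethoxyphenyl)-6,7-dimethoxy-2,3-bis(methoxymethyl)-1,2,3,4-tetrahydronaphthalene | COC[C@H]1Cc2cc(OC)c(OC)cc2[C@@H](c2ccc(OC)c(OC)c2)[C@@H]1COC | target

**Count**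

Total steps: 9. Longest linear sequence: 9 steps (from 1 or 2 to 12).

**Steps most likely to fail**

1. Step 9. The strained bond may resist protonolysis under conditions mild enough for the ethers. Protonation may instead open a lateral ring bond and end in a stilbene after proton loss. Cation 11 may also shed the C2 proton before it cyclises and so scramble C2. The fallback sets out from 10 and returns at 12. Hydrogenolysis of the doubly benzylic cyclobutane bond (H2, Pd/C, EtOAc/AcOH, 50 °C), a reaction typical of cis-1,2-diarylcyclobutanes, should give the dibenzylbutane (2S,3S)-1,4-bis(3,4-dimethoxyphenyl)-2,3-bis(methoxymethyl)butane F1 with both CH2OMe-bearing centres intact. DDQ in CH2Cl2/TFA at 0 °C then abstracts a benzylic hydride; either benzylic position gives the same cation 11 because F1 is C2-symmetric. The same Friedel–Crafts closure, known as the oxidative cyclisation of dibenzylbutane lignans to aryltetralins, delivers 12.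

2. Step 6. Enolisation next to a carboxylate may be slow, the equilibrium may stop short of complete inversion, or adventitious hydroxide may saponify the ester and erase the difference between the two carbons. The fallback sets out from 5 and returns at 9. Fischer esterification (MeOH, H2SO4, 65 °C) gives dimethyl (1R,2S,3R,4S)-3,4-bis(3,4-dimethoxyphenyl)cyclobutane-1,2-dicarboxylate F2 (meso). NaOMe in MeOH equilibrates it, with no carboxylate in the way, to the racemic trans diester F3. Preparative chromatography on a chiral stationary phase separates dimethyl (1S,2S,3R,4S)-3,4-bis(3,4-dimethoxyphenyl)cyclobutane-1,2-dicarboxylate F4, and LiAlH4 in THF reduces it to 9. This path gives up step 5 as well and costs the unwanted half of the material.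

3. Step 5. Discrimination between the enantiotopic carbonyl groups may be weaker than with simpler anhydrides because the aryl groups crowd the bicycle, or its sense may be the opposite one. The fallback sets out from 6 and returns at 8. DMAP-catalysed opening of 6 with (R)-1-phenylethanol in CH2Cl2 gives the two hemiesters as diastereomers, which can be separated by crystallisation or chromatography and assigned by X-ray analysis. They are (1S,2R,3S,4R)-3,4-bis(3,4-dimethoxyphenyl)-2-{[(1R)-1-phenylethoxy]carbonyl}cyclobutane-1-carboxylic acid F5 and its regio-diastereomer (1R,2S,3R,4S)-3,4-bis(3,4-dimethoxyphenyl)-2-{[(1R)-1-phenylethoxy]carbonyl}cyclobutane-1-carboxylic acid F6. NaOMe in MeOH at 65 °C converts F5 into 8 in one operation, by methanolysis of the secondary ester and epimerisation of the ester-bearing carbon; F6 is set aside.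

**Further compounds**

F1 | step 9 | (2S,3S)-1,4-bis(3,4-dimethoxyphenyl)-2,3-bis(methoxymethyl)butane | COC[C@@H](Cc1ccc(OC)c(OC)c1)[C@@H](COC)Cc1ccc(OC)c(OC)c1
F2 | step 6 | dimethyl (1R,2S,3R,4S)-3,4-bis(3,4-dimethoxyphenyl)cyclobutane-1,2-dicarboxylate, meso | COC(=O)[C@H]1[C@@H](C(=O)OC)[C@H](c2ccc(OC)c(OC)c2)[C@@H]1c1ccc(OC)c(OC)c1
F3 | step 6 | racemic trans diester, dimethyl (1S,2S,3R,4S)- and (1R,2R,3S,4R)-3,4-bis(3,4-dimethoxyphenyl)cyclobutane-1,2-dicarboxylate | COC(=O)[C@@H]1[C@@H](C(=O)OC)[C@H](c2ccc(OC)c(OC)c2)[C@@H]1c1ccc(OC)c(OC)c1.COC(=O)[C@H]1[C@H](C(=O)OC)[C@@H](c2ccc(OC)c(OC)c2)[C@H]1c1ccc(OC)c(OC)c1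
F4 | step 6 | dimethyl (1S,2S,3R,4S)-3,4-bis(3,4-dimethoxyphenyl)cyclobutane-1,2-dicarboxylate | COC(=O)[C@@H]1[C@@H](C(=O)OC)[C@H](c2ccc(OC)c(OC)c2)[C@@H]1c1ccc(OC)c(OC)c1
F5 | step 5 | (1S,2R,3S,4R)-3,4-bis(3,4-dimethoxyphenyl)-2-{[(1R)-1-phenylethoxy]carbonyl}cyclobutane-1-carboxylic acid | C[C@@H](OC(=O)[C@H]1[C@@H](C(=O)O)[C@H](c2ccc(OC)c(OC)c2)[C@@H]1c1ccc(OC)c(OC)c1)c1ccccc1
F6 | step 5 | (1R,2S,3R,4S)-3,4-bis(3,4-dimethoxyphenyl)-2-{[(1R)-1-phenylethoxy]carbonyl}cyclobutane-1-carboxylic acid | OC(=O)[C@H]1[C@@H](C(=O)O[C@H](C)c2ccccc2)[C@H](c2ccc(OC)c(OC)c2)[C@@H]1c1ccc(OC)c(OC)c1
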